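# Proposal: total synthesis of CNP0353301.1 via tandem metathesis–dihydroxylation on a C13–C17 lactone template

Remark on numbering and abbreviations: chain atoms run from the ester carbonyl C1 to the terminal methyl C23; cyclohexane atoms are C1′ (carboxyl-bearing) to C6′. TBS = tert-butyldimethylsilyl, TBDPS = tert-butyldiphenylsilyl, TES = triethylsilyl, Nap = naphthalen-2-ylmethyl.

## The problem

The target is a C23 acyl chain esterified through C1 to the axial 3′-hydroxyl of (1′S,3′R,4′S)-3′,4′-dihydroxycyclohexane-1′-carboxylic acid. The chain has no ring of its own, so every bond must be made in the open or on a temporary template. C1–C11 is an all-E tetraenoate ending in a (10Z)-11-chloroalkene, and C12–C19 carries seven stereocentres (C12 methyl, C13–C15 triol, C17 carbinol, C18 chloride, C19 allylic carbinol beside the E C20=C21 alkene). Their relations are 12,13-syn, 13,14-anti, 14,15-anti, 15,17-syn, 17,18-anti and 18,19-anti.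

The secondary chloride is the hardest centre to install late, but once present it can set both neighbours, because nucleophiles add to α-chloro aldehydes anti to chlorine. C17 cannot reach C15 and C14 reliably through an open chain; C14, once set, can bias C13 as an α-oxygenated aldehyde; C12 needs a chiral reagent.

The molecule tolerates little. Chlorohydrins close to epoxides with base, α-chloro aldehydes epimerise and eliminate, the chlorinated pentaenoate is sensitive to light, acid and nucleophiles, the C19 alcohol is allylic, the ester sits beside a free cis-hydroxyl and can migrate, and the acid is free.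

The enabling feature is that C13–C17 with O17 folds into a tetrahydropyran-2-one (carbonyl C13, ring oxygen O17). In that ring the C14 and C15 hydroxyls are cis to each other and trans to the C17 side chain. This is the outcome of syn-dihydroxylation of an endocyclic C14=C15 alkene from the face opposite the C6 substituent of the lactone, and the unsaturated lactone is the ring-closing metathesis product of the acrylate of a homoallylic chlorohydrin.

## Retrosynthesis

**Last operations (49 ⇐ 48 ⇐ 47).** No skeletal bond is cut. All hydroxyls are carried as silyl ethers and the ring acid as an allyl ester, so the end game is a palladium-mediated deallylation of 47 to 48 and one acidic fluoride treatment to 49. Base is avoided because of the chlorohydrins and the migratory ester.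

**C8=C9 (47 ⇒ 31 + 46).** A Horner–Wadsworth–Emmons cut in the middle of the pentaene gives the chlorinated enal 31 (fragment 1, all seven chain stereocentres) and the trienyl phosphonate 46 (fragment 2, cyclohexane plus C1–C8). A cut at the ester C1–O would end the synthesis with acylation of a hindered axial hydroxyl by a complete polyene acid. Cuts at C2=C3 or C4=C5 would force stepwise growth of the polyene on fragment 1. The C8=C9 cut is the most convergent and puts the anion-stabilising group on the fragment without enolisable stereocentres. The forward reaction must give the E alkene without scrambling C6=C7 or touching C12.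

**Fragment 2 (46 ⇒ 45 + 38; 45 ⇒ 39 + 40; 38 ⇒ 32).** The ester C1–O3′ is made from acid 45 and alcohol 38, where neither partner is precious. Acid 45 comes from the C5 aldehyde 39 and the C4 phosphonate 40 (C4=C5), followed by acetate-to-phosphonate exchange through 41–44. Alcohol 38 comes from bromolactone 32, whose lactone fixes C1′ and distinguishes the ring faces. The cis-epoxide 33 is opened trans-diaxially at C3′ (34), and C4′ is inverted by oxidation and reduction (35, 36). Both oxygens end anti to the carboxyl and are differentiated (37, 38). Direct dihydroxylation of a cyclohex-3-enecarboxylate would be shorter but has no facial control.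

**C19–C20 (31 ⇐ 30 ⇐ 29 ⇐ 28 ⇒ 24 + 25).** The butenyl unit from but-1-yne 25 is added to the α-chloro aldehyde 24, so C18 sets C19. An olefination at C20=C21 would not create C19, and an alkene carried from the start would compete in the metathesis and be oxidised by RuO4. The step is placed before the polyene exists, when the only other electrophile is a methyl ester.

**C11–Cl and C9–C10 (24 ⇐ 23 ⇐ 22 ⇒ 21 ⇒ 20).** The (Z)-chloroalkene comes from anti hydrochlorination of ynoate 21, which fixes geometry and regiochemistry together. C9 enters as a chloroformate on the acetylide of 20. A chloro-olefination of a C11 carbonyl would give no geometric control beside the C12 stereocentre.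

**C12–C13 (20 ⇐ 19 ⇒ 15 + 18).** Addition of the chiral allenylstannane 18 (from 16 via 17) to aldehyde 15 makes the bond, both stereocentres and the C10–C11 alkyne at once. A crotylation would give an alkene that must then be converted to the alkyne. The reaction must be syn-selective and must attack the Felkin–Anh face of the α-silyloxy aldehyde; reagent and substrate preferences coincide for the required isomer.

**Opening the template (15 ⇐ 14 ⇐ 13 ⇐ 12 ⇐ 11).** The acyl C13–O17 bond of the lactone is cleaved by aminolysis to the N-methoxy-N-methylamide 13. This frees O17 for silylation (14) and leaves C13 one reduction from the aldehyde. Because the template bond is an ester and not an ether, it opens without touching a stereocentre.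

**Key disconnection (11 ⇒ 10 ⇒ 9).** The two C–O bonds at C14 and C15 and the C14=C15 bond are cut together. Diol 11 comes from dihydropyranone 10, and 10 from acrylate 9 by ring-closing metathesis. The precursor loses one ring and two stereocentres and contains only the chlorohydrin.

**The chlorohydrin (9 ⇒ 7 + 8; 7 ⇒ 5 + 6; 5 ⇐ 4 ⇐ 3 ⇐ 2 ⇐ 1).** Acylation with 8, anti-selective allylboration of α-chloro aldehyde 5 with 6, and derivation of 5 from L-serine 1 with retention at the chlorine-bearing carbon. The chlorine stereocentre comes from the chiral pool and is the origin of all chain stereochemistry.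

## Roads not taken

**Alternative 1:** Iterative boronic ester homologation. The cuts are the bonds CH3–C12, C11–C12, C12–C13, C13–C14 and C14–C15, made one carbon at a time from the chiral methylboronic ester A1. Each cycle inserts a dihalomethyl carbenoid into the C–B bond under direction of the C2-symmetric diol, then displaces the α-chloride with a carbon or alkoxide nucleophile. The product is the C10–C15 boronic ester A2, with C12 methyl and vinyl, three 4-methoxybenzyl ethers and boron on C15.
- Merits: every centre is set by the reagent, no step relies on substrate bias, and the chemistry is uniform.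
- Weak points: boronic esters with a β-oxygen are prone to β-elimination in the next insertion, and three such cycles follow one another. A2 contains nothing of C16–C19, so the chlorine half must still be made and joined at C15, and the 15,17-syn relation must then be created across a methylene in an open chain. The three benzyl-type ethers must be exchanged before the polyene exists. The vinyl group must still become the chloroalkene. Four centres cost about eight cryogenic operations.
- Comparison: this road is better in predictability of absolute configuration and needs no ruthenium chemistry. The chosen plan offers instead two stereocentres, one ring and one C–C bond in a single operation, control that starts at the chlorine stereocentre, and a carbonyl at C13 ready for a convergent union.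

**Alternative 2:** Dihydropyranone cyclocondensation. The cuts are C13–C14 and O–C17. Aldehyde A3 (C11–C13, C12 from the chiral pool) and the oxygenated diene A4 combine under a Lewis acid and then acid, giving the trans-2,3-disubstituted dihydropyranone A5 with a C14 benzoate and a C15 ketone.
- Merits: convergent, C12 comes from a cheap hydroxy ester and not from a tin reagent, and C13 and C14 are set together on a versatile ring.
- Weak points: the ring oxygen of A5 joins C13 to C17 as an ether, whereas both are free carbinols in the target. To release them C17 must pass through the lactol or aldehyde level, so C17, C18 and C19 would all be created afterwards by open-chain additions with 1,3-induction; this is the hardest array left to the least controlled chemistry. The trans C13/C14 outcome depends on the balance of Felkin–Anh against chelation control in A3. The C15 ketone must be reduced selectively. C11 of A3 is still a protected alcohol far from the chloroalkene.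
- Comparison: this road is better at C12–C14 (more convergent, no stoichiometric tin, fewer silyl groups). The chosen plan offers instead a template bond that is an ester and opens cleanly, and a chlorohydrin that is in place before the ring is made and directs it.

**Alternative 3:** Chlorocarbonate cyclisation. The cuts are C17–O and C18–Cl across the E C17=C18 alkene of the homoallylic tert-butyl carbonate A6. An electrophilic chlorine source triggers 6-exo attack of the carbonate oxygen with loss of isobutene. The product is the cis-4,6-disubstituted 1,3-dioxan-2-one A7 with the C18 chloride in the side chain.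
- Merits: two heteroatom stereocentres from one alkene in one step, late introduction of chlorine so no α-chloro aldehyde is handled, and a chair-like closure that favours the 15,17-syn diol.
- Weak points: chlorine electrophiles give less bridged, more cation-like intermediates than iodine, so regio- and diastereoselectivity are less secure. The alkene is deactivated by the allylic C19 oxygen. The cyclic carbonate must later be removed with base or alkoxide, which liberates the C17 alkoxide anti to the C18 chloride, the arrangement that closes to an epoxide. A6 presupposes a separate synthesis of the C12–C15 tetrad and leaves C19 open.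
- Comparison: this road is better in step economy for the C15→C17→C18 relay and in introducing chlorine late. The chosen plan offers instead a chlorine configuration secured from serine, two flanking carbinols made by the same documented anti addition, and template opening under non-basic aluminium amide conditions.

Key step: step 7

Remark on starting materials: bromolactone 32 and aldehyde 39 are taken as purchased. 32 is an intermediate of edoxaban manufacture, one bromolactonisation from (S)-cyclohex-3-ene-1-carboxylic acid; 39 is the C5 acetate aldehyde of industrial retinoid chemistry.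

## Route

### Fragment 1, part A: the C13–C19 lactone (steps 1–7)

Step 1
Reactants: 1 L-serine
Product: 2 (S)-2-chloro-3-hydroxypropanoic acid
Conditions: NaNO2, 6 M aq. HCl, 0 °C → rt
Reagents that add atoms: HCl (hydrochloric acid), Cl
Why: Diazotisation of the α-amino acid; the carboxylate expels N2 to an α-lactone that chloride opens, so two inversions leave the future C18 with retained (S) configuration.

Step 2
Reactants: 2 (S)-2-chloro-3-hydroxypropanoic acid
Product: 3 methyl (S)-2-chloro-3-hydroxypropanoate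
Conditions: HCl (1.25 M in MeOH), rt
Reagents that add atoms: methanol, CO
Why: Fischer esterification; the chlorine-bearing centre is not enolised under acid.

Step 3
Reactants: 3 methyl (S)-2-chloro-3-hydroxypropanoate
Product: 4 methyl (S)-3-(tert-butyldiphenylsilyloxy)-2-chloropropanoate
Conditions: TBDPSCl, imidazole, CH2Cl2, 0 °C → rt
Reagents that add atoms: tert-butyl(chloro)diphenylsilane, CC(C)(C)[Si](Cl)(c1ccccc1)c1ccccc1
Why: Silylation of the primary alcohol with a base too weak to cause glycidate formation or elimination; this robust silyl ether should survive RuO4 and the later acidic steps.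

Step 4
Reactants: 4 methyl (S)-3-(tert-butyldiphenylsilyloxy)-2-chloropropanoate
Product: 5 (S)-3-(tert-butyldiphenylsilyloxy)-2-chloropropanal
Conditions: i-Bu2AlH (1.1 equiv), CH2Cl2, −78 °C; MeOH, aq. KNaC4H4O6
Reagents that add atoms: none
Why: Partial reduction of the activated α-chloro ester; the aluminium hemiacetal is stable at −78 °C and releases the aldehyde on work-up, which is used at once to avoid epimerisation.

Step 5
Reactants: 5 (S)-3-(tert-butyldiphenylsilyloxy)-2-chloropropanal, 6 allylboronic acid pinacol ester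
Product: 7 (2S,3R)-1-(tert-butyldiphenylsilyloxy)-2-chlorohex-5-en-3-ol
Conditions: CH2Cl2, rt; aq. pH 7 buffer
Reagents that add atoms: none
Why: Allylboration through a closed chair transition state in the Cornforth arrangement (C=O anti to C–Cl, attack past hydrogen) should set C17 anti to the chloride (17R).

Step 6
Reactants: 7 (2S,3R)-1-(tert-butyldiphenylsilyloxy)-2-chlorohex-5-en-3-ol, 8 acryloyl chloride
Product: 9 (2S,3R)-1-(tert-butyldiphenylsilyloxy)-2-chlorohex-5-en-3-yl prop-2-enoate
Conditions: i-Pr2NEt, DMAP (cat.), CH2Cl2, −20 → 0 °C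
Reagents that add atoms: none
Why: O-Acylation of the secondary chlorohydrin with an amine base too weak to close the epoxide; it brings in C13 and C14.

Step 7
Reactants: 9 (2S,3R)-1-(tert-butyldiphenylsilyloxy)-2-chlorohex-5-en-3-yl prop-2-enoate
Product: 11 (3S,4S,6R)-6-[(1S)-2-(tert-butyldiphenylsilyloxy)-1-chloroethyl]-3,4-dihydroxyoxan-2-one, via (6R)-6-[(1S)-2-(tert-butyldiphenylsilyloxy)-1-chloroethyl]-5,6-dihydro-2H-pyran-2-one 10 (not isolated)
Conditions: [RuCl2(=CHPh)(H2IMes)(PCy3)] (second-generation Grubbs catalyst, 5 mol %), EtOAc (5 mM), 70 °C; then MeCN, H2O, NaIO4 (1.5 equiv), CeCl3·7H2O (10 mol %), 0 °C, 10–15 min; aq. Na2S2O3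
Reagents that add atoms: NaIO4 (sodium periodate), [Na+].[O-]I(=O)(=O)=O; water, O
Why: This is a tandem ring-closing metathesis–dihydroxylation; the closest known reaction type is ruthenium-catalysed ring closure followed in the same flask by oxidation of the spent carbene to RuO4 for syn-dihydroxylation. The ruthenium carbene loads at the terminal allyl alkene by [2+2] cycloaddition and cycloreversion and then closes onto the acrylate, releasing ethylene and forming C14=C15 in the six-membered lactone 10; the ring closes by metathesis with the ester inside it and admits only the Z alkene. NaIO4 with CeCl3·7H2O then converts the ruthenium residue into RuO4 (octavalent ruthenium), which adds to the electron-poor ring alkene by [3+2] cycloaddition, and hydrolysis of the ruthenate ester frees the diol while periodate reoxidises the metal. C14 and C15 are created together: their cis relation follows from the suprafacial addition, and their absolute sense from C17. In the half-chair of 10 the C17 side chain is pseudo-equatorial and the pseudo-axial C16–H lies on the same face, so the oxidant should enter from the opposite face, as osmium does with 6-substituted dihydropyranones. The step needs this facial selectivity and chemoselectivity for a single alkene. Both terminal alkenes are consumed in the ring closure, and the silyl ether, the chloride and the lactone should be inert to a short exposure at 0 °C. The Lewis acid keeps the dihydroxylation fast, which limits glycol cleavage.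

### Fragment 1, part B: opening the template and the C12–C13 union (steps 8–15)

Step 8
Reactants: 11 (3S,4S,6R)-6-[(1S)-2-(tert-butyldiphenylsilyloxy)-1-chloroethyl]-3,4-dihydroxyoxan-2-one
Product: 12 (3S,4S,6R)-3,4-bis(tert-butyldimethylsilyloxy)-6-[(1S)-2-(tert-butyldiphenylsilyloxy)-1-chloroethyl]oxan-2-one
Conditions: TBSOTf (2.6 equiv), 2,6-lutidine, CH2Cl2, 0 °C → rt
Reagents that add atoms: tert-butyldimethylsilyl trifluoromethanesulfonate, CC(C)(C)[Si](C)(C)OS(=O)(=O)C(F)(F)F
Why: Silylation of both secondary hydroxyls with a hindered pyridine base that does not epimerise C14; silyl ethers are chosen over an acetal so that the end game needs no aqueous protic acid.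

Step 9
Reactants: 12 (3S,4S,6R)-3,4-bis(tert-butyldimethylsilyloxy)-6-[(1S)-2-(tert-butyldiphenylsilyloxy)-1-chloroethyl]oxan-2-one
Product: 13 (2S,3S,5R,6S)-2,3-bis(tert-butyldimethylsilyloxy)-7-(tert-butyldiphenylsilyloxy)-6-chloro-5-hydroxy-N-methoxy-N-methylheptanamide
Conditions: MeNH(OMe)·HCl, AlMe3, CH2Cl2, 0 °C → rt
Reagents that add atoms: N,O-dimethylhydroxylamine hydrochloride, CNOC.Cl
Why: Aminolysis of the δ-lactone by the aluminium amide (Weinreb amide formation) cleaves the acyl C13–O17 bond; the aluminium alkoxide at C17 is not basic enough to displace the neighbouring chloride.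

Step 10
Reactants: 13 (2S,3S,5R,6S)-2,3-bis(tert-butyldimethylsilyloxy)-7-(tert-butyldiphenylsilyloxy)-6-chloro-5-hydroxy-N-methoxy-N-methylheptanamide
Product: 14 (2S,3S,5R,6S)-2,3,5-tris(tert-butyldimethylsilyloxy)-7-(tert-butyldiphenylsilyloxy)-6-chloro-N-methoxy-N-methylheptanamide
Conditions: TBSOTf, 2,6-lutidine, CH2Cl2, −78 → 0 °C
Reagents that add atoms: tert-butyldimethylsilyl trifluoromethanesulfonate, CC(C)(C)[Si](C)(C)OS(=O)(=O)C(F)(F)F
Why: Silylation of the freed C17 hydroxyl prevents relactonisation and later lactol formation.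

Step 11
Reactants: 14 (2S,3S,5R,6S)-2,3,5-tris(tert-butyldimethylsilyloxy)-7-(tert-butyldiphenylsilyloxy)-6-chloro-N-methoxy-N-methylheptanamide
Product: 15 (2S,3S,5R,6S)-2,3,5-tris(tert-butyldimethylsilyloxy)-7-(tert-butyldiphenylsilyloxy)-6-chloroheptanal
Conditions: i-Bu2AlH, THF, −78 °C; aq. KNaC4H4O6
Reagents that add atoms: none
Why: Reduction of the N-methoxy-N-methylamide stops at the chelated hemiaminal and gives the α-silyloxy aldehyde without over-reduction.

Step 12
Reactants: 16 but-3-yn-2-ol (a single enantiomer, chosen to deliver 19 in step 14)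
Product: 17 but-3-yn-2-yl methanesulfonate
Conditions: MsCl, Et3N, CH2Cl2, −78 → 0 °C
Reagents that add atoms: methanesulfonyl chloride, CS(=O)(=O)Cl
Why: Sulfonylation of the propargylic alcohol without touching the stereocentre.

Step 13
Reactants: 17 but-3-yn-2-yl methanesulfonate
Product: 18 tributyl(buta-1,2-dien-1-yl)stannane
Conditions: Bu3SnH, LiN(i-Pr)2, THF, 0 °C; CuBr·SMe2, −78 °C; then 17, −78 °C
Reagents that add atoms: tributyltin hydride, CCCC[SnH](CCCC)CCCC
Why: Anti SN2′ displacement of the propargylic mesylate by the stannylcuprate converts central into axial chirality and should give one enantiomer of the allene.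

Step 14
Reactants: 15 (2S,3S,5R,6S)-2,3,5-tris(tert-butyldimethylsilyloxy)-7-(tert-butyldiphenylsilyloxy)-6-chloroheptanal, 18 tributyl(buta-1,2-dien-1-yl)stannane (the enantiomer that delivers the (3S,4R) product)
Product: 19 (3S,4R,5R,6S,8R,9S)-5,6,8-tris(tert-butyldimethylsilyloxy)-10-(tert-butyldiphenylsilyloxy)-9-chloro-3-methyldec-1-yn-4-ol
Conditions: BF3·OEt2, CH2Cl2, −78 °C
Reagents that add atoms: none
Why: Lewis-acid-promoted anti SE2′ addition of the allenylstannane through an open transition state gives the 12,13-syn homopropargylic alcohol; C12 is fixed by the axial chirality of 18, and the aldehyde reacts on its Felkin–Anh face (13,14-anti), which is the matched pairing.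

Step 15
Reactants: 19 (3S,4R,5R,6S,8R,9S)-5,6,8-tris(tert-butyldimethylsilyloxy)-10-(tert-butyldiphenylsilyloxy)-9-chloro-3-methyldec-1-yn-4-ol
Product: 20 (3S,4R,5S,6S,8R,9S)-4,5,6,8-tetrakis(tert-butyldimethylsilyloxy)-10-(tert-butyldiphenylsilyloxy)-9-chloro-3-methyldec-1-yne
Conditions: TBSOTf, 2,6-lutidine, CH2Cl2, 0 °C → rt
Reagents that add atoms: tert-butyldimethylsilyl trifluoromethanesulfonate, CC(C)(C)[Si](C)(C)OS(=O)(=O)C(F)(F)F
Why: Silylation of the hindered C13 hydroxyl with the triflate before the alkyne is metallated.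

### Fragment 1, part C: chloroalkene, C19 carbinol and the enal (steps 16–23)

Step 16
Reactants: 20 (3S,4R,5S,6S,8R,9S)-4,5,6,8-tetrakis(tert-butyldimethylsilyloxy)-10-(tert-butyldiphenylsilyloxy)-9-chloro-3-methyldec-1-yne
Product: 21 methyl (4S,5R,6S,7S,9R,10S)-5,6,7,9-tetrakis(tert-butyldimethylsilyloxy)-11-(tert-butyldiphenylsilyloxy)-10-chloro-4-methylundec-2-ynoate
Conditions: n-BuLi, THF, −78 °C; ClCO2Me, −78 → −20 °C
Reagents that add atoms: methyl chloroformate, COC(=O)Cl
Why: Deprotonation of the terminal alkyne and C-acylation of the lithium acetylide adds C9; the secondary chloride should be inert to n-BuLi at −78 °C on this time scale.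

Step 17
Reactants: 21 methyl (4S,5R,6S,7S,9R,10S)-5,6,7,9-tetrakis(tert-butyldimethylsilyloxy)-11-(tert-butyldiphenylsilyloxy)-10-chloro-4-methylundec-2-ynoate
Product: 22 methyl (2Z,4R,5R,6S,7S,9R,10S)-5,6,7,9-tetrakis(tert-butyldimethylsilyloxy)-11-(tert-butyldiphenylsilyloxy)-3,10-dichloro-4-methylundec-2-enoate
Conditions: LiCl (5 equiv), AcOH (5 equiv), MeCN, 80 °C
Reagents that add atoms: LiCl (lithium chloride), [Li+].[Cl-]
Why: Conjugate hydrochlorination of the 2-ynoate: chloride adds at C11 and the allenolate is protonated anti, so chlorine and the ester end cis, the (10Z) geometry of the target; stoichiometric AcOH in MeCN should spare the silyl ethers.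

Step 18
Reactants: 22 methyl (2Z,4R,5R,6S,7S,9R,10S)-5,6,7,9-tetrakis(tert-butyldimethylsilyloxy)-11-(tert-butyldiphenylsilyloxy)-3,10-dichloro-4-methylundec-2-enoate
Product: 23 methyl (2Z,4R,5R,6S,7S,9R,10S)-5,6,7,9-tetrakis(tert-butyldimethylsilyloxy)-3,10-dichloro-11-hydroxy-4-methylundec-2-enoate
Conditions: Bu4NF, AcOH (1:1), THF, 0 °C → rt
Reagents that add atoms: none
Why: Buffered fluoride should remove the unhindered primary silyl ether, whose β-chlorine makes the alkoxide a better leaving group, faster than the four hindered secondary ethers; AcOH keeps the medium from closing the chlorohydrin.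

Step 19
Reactants: 23 methyl (2Z,4R,5R,6S,7S,9R,10S)-5,6,7,9-tetrakis(tert-butyldimethylsilyloxy)-3,10-dichloro-11-hydroxy-4-methylundec-2-enoate
Product: 24 methyl (2Z,4R,5R,6S,7S,9R,10R)-5,6,7,9-tetrakis(tert-butyldimethylsilyloxy)-3,10-dichloro-4-methyl-11-oxoundec-2-enoate
Conditions: Dess–Martin periodinane, NaHCO3, CH2Cl2, 0 °C → rt
Reagents that add atoms: none
Why: Buffered Dess–Martin oxidation gives the α-chloro aldehyde under non-basic conditions; it is used without purification.

Step 20
Reactants: 24 methyl (2Z,4R,5R,6S,7S,9R,10R)-5,6,7,9-tetrakis(tert-butyldimethylsilyloxy)-3,10-dichloro-4-methyl-11-oxoundec-2-enoate, 25 but-1-yne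
Product: 28 methyl (2Z,4R,5R,6S,7S,9R,10S,11S,12E)-5,6,7,9-tetrakis(tert-butyldimethylsilyloxy)-3,10-dichloro-11-hydroxy-4-methylpentadeca-2,12-dienoate, via (E)-but-1-enyl(chloro)zirconocene 26 (not isolated), via (E)-but-1-enyl(methyl)zinc 27 (not isolated)
Conditions: 25, Cp2Zr(H)Cl, CH2Cl2, 0 °C → rt; Me2Zn, −65 °C; then 24, −65 → 0 °C
Reagents that add atoms: none
Why: Hydrozirconation gives the (E)-alkenylzirconium species and transmetallation gives an alkenylzinc reagent that adds to aldehydes but not to esters; addition to the α-chloro aldehyde in the Cornforth (polar Felkin–Anh) sense should set C19 anti to chlorine (19S).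

Step 21
Reactants: 28 methyl (2Z,4R,5R,6S,7S,9R,10S,11S,12E)-5,6,7,9-tetrakis(tert-butyldimethylsilyloxy)-3,10-dichloro-11-hydroxy-4-methylpentadeca-2,12-dienoate
Product: 29 methyl (2Z,4R,5R,6S,7S,9R,10R,11S,12E)-5,6,7,9-tetrakis(tert-butyldimethylsilyloxy)-3,10-dichloro-4-methyl-11-(triethylsilyloxy)pentadeca-2,12-dienoate
Conditions: TESOTf, 2,6-lutidine, CH2Cl2, −78 °C
Reagents that add atoms: triethylsilyl trifluoromethanesulfonate, CC[Si](CC)(CC)OS(=O)(=O)C(F)(F)F
Why: Silylation of the allylic alcohol so that it survives hydride, oxidation and olefination; no base strong enough to close the chlorohydrin is present.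

Step 22
Reactants: 29 methyl (2Z,4R,5R,6S,7S,9R,10R,11S,12E)-5,6,7,9-tetrakis(tert-butyldimethylsilyloxy)-3,10-dichloro-4-methyl-11-(triethylsilyloxy)pentadeca-2,12-dienoate
Product: 30 (2Z,4R,5R,6S,7S,9R,10R,11S,12E)-5,6,7,9-tetrakis(tert-butyldimethylsilyloxy)-3,10-dichloro-4-methyl-11-(triethylsilyloxy)pentadeca-2,12-dien-1-ol
Conditions: i-Bu2AlH (2.5 equiv), CH2Cl2, −78 °C; aq. KNaC4H4O6
Reagents that add atoms: none
Why: 1,2-Reduction of the chloroenoate to the allylic alcohol; alkenyl chloride and silyl ethers are inert to the aluminium hydride.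

Step 23
Reactants: 30 (2Z,4R,5R,6S,7S,9R,10R,11S,12E)-5,6,7,9-tetrakis(tert-butyldimethylsilyloxy)-3,10-dichloro-4-methyl-11-(triethylsilyloxy)pentadeca-2,12-dien-1-ol
Product: 31 (2Z,4R,5R,6S,7S,9R,10R,11S,12E)-5,6,7,9-tetrakis(tert-butyldimethylsilyloxy)-3,10-dichloro-4-methyl-11-(triethylsilyloxy)pentadeca-2,12-dienal
Conditions: Dess–Martin periodinane, NaHCO3, CH2Cl2, 0 °C
Reagents that add atoms: none
Why: Dess–Martin oxidation of the only free hydroxyl gives the (Z)-3-chloroenal without isomerisation.

### Fragment 2, part A: the cyclohexanol (steps 24–29)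

Step 24
Reactants: 32 (1S,4S,5S)-4-bromo-6-oxabicyclo[3.2.1]octan-7-one
Product: 33 allyl (1S,3S,6R)-7-oxabicyclo[4.1.0]heptane-3-carboxylate
Conditions: K2CO3, allyl alcohol, 0 °C → rt
Reagents that add atoms: allyl alcohol, C=CCO
Why: Alkoxide opens the lactone at the acyl carbon and the freed C3′ alkoxide displaces the trans bromide at C4′ (intramolecular SN2), giving the epoxide cis to the new allyl ester.

Step 25
Reactants: 33 allyl (1S,3S,6R)-7-oxabicyclo[4.1.0]heptane-3-carboxylate
Product: 34 allyl (1S,3R,4R)-4-hydroxy-3-(naphthalen-2-ylmethoxy)cyclohexane-1-carboxylate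
Conditions: naphthalen-2-ylmethanol (3 equiv), BF3·OEt2 (10 mol %), CH2Cl2, −20 °C → rt
Reagents that add atoms: naphthalen-2-ylmethanol, OCc1ccc2ccccc2c1
Why: Lewis-acid-catalysed trans-diaxial opening (Fürst–Plattner) of the half-chair with equatorial ester: the alcohol attacks C3′ with inversion, as nitrogen nucleophiles are known to do on this epoxide, and places O3′ anti to the carboxyl.

Step 26
Reactants: 34 allyl (1S,3R,4R)-4-hydroxy-3-(naphthalen-2-ylmethoxy)cyclohexane-1-carboxylate
Product: 35 allyl (1S,3R)-3-(naphthalen-2-ylmethoxy)-4-oxocyclohexane-1-carboxylate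
Conditions: Dess–Martin periodinane, NaHCO3, CH2Cl2, rt
Reagents that add atoms: none
Why: Oxidation removes the C4′ carbinol of the wrong configuration under non-epimerising conditions.

Step 27
Reactants: 35 allyl (1S,3R)-3-(naphthalen-2-ylmethoxy)-4-oxocyclohexane-1-carboxylate
Product: 36 allyl (1S,3R,4S)-4-hydroxy-3-(naphthalen-2-ylmethoxy)cyclohexane-1-carboxylate
Conditions: LiBH(s-Bu)3 (L-selectride), THF, −78 °C; aq. NH4Cl
Reagents that add atoms: none
Why: The bulky hydride reduces 2-alkoxycyclohexanones anti to the adjacent ether and should give the cis alkoxy alcohol (4′S); the ketone reacts much faster than the ester at −78 °C.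

Step 28
Reactants: 36 allyl (1S,3R,4S)-4-hydroxy-3-(naphthalen-2-ylmethoxy)cyclohexane-1-carboxylate
Product: 37 allyl (1S,3R,4S)-4-(tert-butyldimethylsilyloxy)-3-(naphthalen-2-ylmethoxy)cyclohexane-1-carboxylate
Conditions: TBSOTf, 2,6-lutidine, CH2Cl2, 0 °C
Reagents that add atoms: tert-butyldimethylsilyl trifluoromethanesulfonate, CC(C)(C)[Si](C)(C)OS(=O)(=O)C(F)(F)F
Why: Silylation of the C4′ hydroxyl, the one that must stay masked during esterification and olefination.

Step 29
Reactants: 37 allyl (1S,3R,4S)-4-(tert-butyldimethylsilyloxy)-3-(naphthalen-2-ylmethoxy)cyclohexane-1-carboxylate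
Product: 38 allyl (1S,3R,4S)-4-(tert-butyldimethylsilyloxy)-3-hydroxycyclohexane-1-carboxylate
Conditions: DDQ, CH2Cl2/pH 7 buffer, rt
Reagents that add atoms: none
Why: Oxidative cleavage of the naphthylmethyl ether frees the C3′ hydroxyl; the silyl ether and the allyl ester are inert.

### Fragment 2, part B: the trienyl phosphonate and its ester (steps 30–35)

Step 30
Reactants: 39 (E)-4-acetoxy-2-methylbut-2-enal, 40 triethyl 4-phosphonocrotonate
Product: 41 ethyl (2E,4E,6E)-8-acetoxy-6-methylocta-2,4,6-trienoate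
Conditions: 40, LiN(SiMe3)2, THF, −78 °C; then 39, −78 → 0 °C
Reagents that add atoms: none
Why: Horner–Wadsworth–Emmons reaction of the vinylogous phosphonate anion at its α-carbon with the enal should give the new C4=C5 bond E; the C6=C7 geometry comes from 39.

Step 31
Reactants: 41 ethyl (2E,4E,6E)-8-acetoxy-6-methylocta-2,4,6-trienoate
Product: 42 ethyl (2E,4E,6E)-8-hydroxy-6-methylocta-2,4,6-trienoate
Conditions: K2CO3 (cat.), EtOH, 0 °C → rt
Reagents that add atoms: none
Why: Transesterification of the allylic acetate in ethanol leaves the ethyl ester unchanged.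

Step 32
Reactants: 42 ethyl (2E,4E,6E)-8-hydroxy-6-methylocta-2,4,6-trienoate
Product: 43 ethyl (2E,4E,6E)-8-bromo-6-methylocta-2,4,6-trienoate
Conditions: CBr4, PPh3, CH2Cl2, 0 °C
Reagents that add atoms: carbon tetrabromide, BrC(Br)(Br)Br
Why: Appel bromination of the primary allylic alcohol under neutral conditions; the bromide is used crude.

Step 33
Reactants: 43 ethyl (2E,4E,6E)-8-bromo-6-methylocta-2,4,6-trienoate
Product: 44 ethyl (2E,4E,6E)-8-(diethoxyphosphoryl)-6-methylocta-2,4,6-trienoate
Conditions: P(OEt)3, toluene, 100 °C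
Reagents that add atoms: triethyl phosphite, CCOP(OCC)OCC
Why: Michaelis–Arbuzov reaction of the allylic bromide, as used for retinoid phosphonates.

Step 34
Reactants: 44 ethyl (2E,4E,6E)-8-(diethoxyphosphoryl)-6-methylocta-2,4,6-trienoate
Product: 45 (2E,4E,6E)-8-(diethoxyphosphoryl)-6-methylocta-2,4,6-trienoic acid
Conditions: LiOH, THF/H2O, 0 °C → rt; 1 M HCl to pH 3
Reagents that add atoms: LiOH (lithium hydroxide), [Li+].[OH-]
Why: Saponification of the carboxylic ester; the phosphonate diester is stable to aqueous LiOH.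

Step 35
Reactants: 45 (2E,4E,6E)-8-(diethoxyphosphoryl)-6-methylocta-2,4,6-trienoic acid, 38 allyl (1S,3R,4S)-4-(tert-butyldimethylsilyloxy)-3-hydroxycyclohexane-1-carboxylate
Product: 46 allyl (1S,3R,4S)-4-(tert-butyldimethylsilyloxy)-3-{[(2E,4E,6E)-8-(diethoxyphosphoryl)-6-methylocta-2,4,6-trienoyl]oxy}cyclohexane-1-carboxylate
Conditions: EDC·HCl, DMAP, CH2Cl2, 0 °C → rt
Reagents that add atoms: none
Why: Carbodiimide/DMAP (Steglich) esterification of the axial C3′ hydroxyl, the only free hydroxyl of 38.

### Union and end game (steps 36–38)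

Step 36
Reactants: 31 (2Z,4R,5R,6S,7S,9R,10R,11S,12E)-5,6,7,9-tetrakis(tert-butyldimethylsilyloxy)-3,10-dichloro-4-methyl-11-(triethylsilyloxy)pentadeca-2,12-dienal, 46 allyl (1S,3R,4S)-4-(tert-butyldimethylsilyloxy)-3-{[(2E,4E,6E)-8-(diethoxyphosphoryl)-6-methylocta-2,4,6-trienoyl]oxy}cyclohexane-1-carboxylate
Product: 47 allyl (1S,3R,4S)-4-(tert-butyldimethylsilyloxy)-3-{[(2E,4E,6E,8E,10Z,12R,13R,14S,15S,17R,18R,19S,20E)-13,14,15,17-tetrakis(tert-butyldimethylsilyloxy)-11,18-dichloro-6,12-dimethyl-19-(triethylsilyloxy)tricosa-2,4,6,8,10,20-hexaenoyl]oxy}cyclohexane-1-carboxylate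
Conditions: 46, LiN(SiMe3)2, THF, −78 °C; then 31, −78 → 0 °C, dark
Reagents that add atoms: none
Why: Horner–Wadsworth–Emmons union: the extended phosphonate anion is formed first and reacts at C8 with the enal, so no free base meets the γ-stereocentre C12, and the stabilised anion should give the E C8=C9 alkene.

Step 37
Reactants: 47 allyl ester (fully silylated)
Product: 48 (1S,3R,4S)-4-(tert-butyldimethylsilyloxy)-3-{[(2E,4E,6E,8E,10Z,12R,13R,14S,15S,17R,18R,19S,20E)-13,14,15,17-tetrakis(tert-butyldimethylsilyloxy)-11,18-dichloro-6,12-dimethyl-19-(triethylsilyloxy)tricosa-2,4,6,8,10,20-hexaenoyl]oxy}cyclohexane-1-carboxylic acid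
Conditions: Pd(PPh3)4 (5 mol %), N-methylaniline, THF, rt, dark
Reagents that add atoms: none
Why: Zerovalent palladium ionises the allyl ester to a π-allyl complex that the weakly basic aniline traps; alkenyl chloride, silyl ethers and the polyene ester should not react.

Step 38
Reactants: 48 carboxylic acid (fully silylated)
Product: 49 (1S,3R,4S)-3-{[(2E,4E,6E,8E,10Z,12R,13R,14S,15S,17R,18R,19S,20E)-11,18-dichloro-13,14,15,17,19-pentahydroxy-6,12-dimethyltricosa-2,4,6,8,10,20-hexaenoyl]oxy}-4-hydroxycyclohexane-1-carboxylic acid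
Conditions: HF·pyridine, pyridine, THF, 0 °C → rt, dark
Reagents that add atoms: none
Why: Acidic fluoride cleaves the triethylsilyl ether and the five tert-butyldimethylsilyl ethers without base, so the chlorohydrins should not close and the ester should not migrate.

## Compound list

1 | L-serine | N[C@@H](CO)C(=O)O | starting material
2 | (S)-2-chloro-3-hydroxypropanoic acid | OC[C@H](Cl)C(=O)O | intermediate
3 | methyl (S)-2-chloro-3-hydroxypropanoate | OC[C@H](Cl)C(=O)OC | intermediate
4 | methyl (S)-3-(tert-butyldiphenylsilyloxy)-2-chloropropanoate | CC(C)(C)[Si](c1ccccc1)(c1ccccc1)OC[C@H](Cl)C(=O)OC | intermediate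
5 | (S)-3-(tert-butyldiphenylsilyloxy)-2-chloropropanal | CC(C)(C)[Si](c1ccccc1)(c1ccccc1)OC[C@H](Cl)C=O | intermediate
6 | allylboronic acid pinacol ester | C=CCB1OC(C)(C)C(C)(C)O1 | starting material
7 | (2S,3R)-1-(tert-butyldiphenylsilyloxy)-2-chlorohex-5-en-3-ol | CC(C)(C)[Si](c1ccccc1)(c1ccccc1)OC[C@H](Cl)[C@H](O)CC=C | intermediate
8 | acryloyl chloride | C=CC(Cl)=O | starting material
9 | (2S,3R)-1-(tert-butyldiphenylsilyloxy)-2-chlorohex-5-en-3-yl prop-2-enoate | CC(C)(C)[Si](c1ccccc1)(c1ccccc1)OC[C@H](Cl)[C@H](OC(=O)C=C)CC=C | intermediate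
10 | (6R)-6-[(1S)-2-(tert-butyldiphenylsilyloxy)-1-chloroethyl]-5,6-dihydro-2H-pyran-2-one | CC(C)(C)[Si](c1ccccc1)(c1ccccc1)OC[C@H](Cl)[C@H]1CC=CC(=O)O1 | intermediate (not isolated)
11 | (3S,4S,6R)-6-[(1S)-2-(tert-butyldiphenylsilyloxy)-1-chloroethyl]-3,4-dihydroxyoxan-2-one | CC(C)(C)[Si](c1ccccc1)(c1ccccc1)OC[C@H](Cl)[C@H]1C[C@H](O)[C@H](O)C(=O)O1 | intermediate
12 | (3S,4S,6R)-3,4-bis(TBS-oxy)-6-[(1S)-2-(TBDPS-oxy)-1-chloroethyl]oxan-2-one | CC(C)(C)[Si](c1ccccc1)(c1ccccc1)OC[C@H](Cl)[C@H]1C[C@H](O[Si](C)(C)C(C)(C)C)[C@H](O[Si](C)(C)C(C)(C)C)C(=O)O1 | intermediate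
13 | (2S,3S,5R,6S)-2,3-bis(TBS-oxy)-7-(TBDPS-oxy)-6-chloro-5-hydroxy-N-methoxy-N-methylheptanamide | CC(C)(C)[Si](c1ccccc1)(c1ccccc1)OC[C@H](Cl)[C@H](O)C[C@H](O[Si](C)(C)C(C)(C)C)[C@H](O[Si](C)(C)C(C)(C)C)C(=O)N(C)OC | intermediate
14 | (2S,3S,5R,6S)-2,3,5-tris(TBS-oxy)-7-(TBDPS-oxy)-6-chloro-N-methoxy-N-methylheptanamide | CC(C)(C)[Si](c1ccccc1)(c1ccccc1)OC[C@H](Cl)[C@H](O[Si](C)(C)C(C)(C)C)C[C@H](O[Si](C)(C)C(C)(C)C)[C@H](O[Si](C)(C)C(C)(C)C)C(=O)N(C)OC | intermediate
15 | (2S,3S,5R,6S)-2,3,5-tris(TBS-oxy)-7-(TBDPS-oxy)-6-chloroheptanal (C13 aldehyde) | CC(C)(C)[Si](c1ccccc1)(c1ccccc1)OC[C@H](Cl)[C@H](O[Si](C)(C)C(C)(C)C)C[C@H](O[Si](C)(C)C(C)(C)C)[C@H](O[Si](C)(C)C(C)(C)C)C=O | intermediate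
16 | but-3-yn-2-ol (the appropriate enantiomer; 16–18 drawn without their configuration) | CC(O)C#C | starting material
17 | but-3-yn-2-yl methanesulfonate | CC(OS(C)(=O)=O)C#C | intermediate
18 | tributyl(buta-1,2-dien-1-yl)stannane | [H]C(C)=C=C([H])[Sn](CCCC)(CCCC)CCCC | intermediate
19 | (3S,4R,5R,6S,8R,9S)-5,6,8-tris(TBS-oxy)-10-(TBDPS-oxy)-9-chloro-3-methyldec-1-yn-4-ol (C10–C19) | CC(C)(C)[Si](c1ccccc1)(c1ccccc1)OC[C@H](Cl)[C@H](O[Si](C)(C)C(C)(C)C)C[C@H](O[Si](C)(C)C(C)(C)C)[C@H](O[Si](C)(C)C(C)(C)C)[C@H](O)[C@@H](C)C#C | intermediate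
20 | (3S,4R,5S,6S,8R,9S)-4,5,6,8-tetrakis(TBS-oxy)-10-(TBDPS-oxy)-9-chloro-3-methyldec-1-yne | CC(C)(C)[Si](c1ccccc1)(c1ccccc1)OC[C@H](Cl)[C@H](O[Si](C)(C)C(C)(C)C)C[C@H](O[Si](C)(C)C(C)(C)C)[C@H](O[Si](C)(C)C(C)(C)C)[C@H](O[Si](C)(C)C(C)(C)C)[C@@H](C)C#C | intermediate
21 | methyl (4S,5R,6S,7S,9R,10S)-5,6,7,9-tetrakis(TBS-oxy)-11-(TBDPS-oxy)-10-chloro-4-methylundec-2-ynoate (C9–C19) | CC(C)(C)[Si](c1ccccc1)(c1ccccc1)OC[C@H](Cl)[C@H](O[Si](C)(C)C(C)(C)C)C[C@H](O[Si](C)(C)C(C)(C)C)[C@H](O[Si](C)(C)C(C)(C)C)[C@H](O[Si](C)(C)C(C)(C)C)[C@@H](C)C#CC(=O)OC | intermediate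
22 | methyl (2Z,4R,5R,6S,7S,9R,10S)-5,6,7,9-tetrakis(TBS-oxy)-11-(TBDPS-oxy)-3,10-dichloro-4-methylundec-2-enoate | CC(C)(C)[Si](c1ccccc1)(c1ccccc1)OC[C@H](Cl)[C@H](O[Si](C)(C)C(C)(C)C)C[C@H](O[Si](C)(C)C(C)(C)C)[C@H](O[Si](C)(C)C(C)(C)C)[C@H](O[Si](C)(C)C(C)(C)C)[C@@H](C)/C(Cl)=C/C(=O)OC | intermediate
23 | methyl (2Z,4R,5R,6S,7S,9R,10S)-5,6,7,9-tetrakis(TBS-oxy)-3,10-dichloro-11-hydroxy-4-methylundec-2-enoate | OC[C@H](Cl)[C@H](O[Si](C)(C)C(C)(C)C)C[C@H](O[Si](C)(C)C(C)(C)C)[C@H](O[Si](C)(C)C(C)(C)C)[C@H](O[Si](C)(C)C(C)(C)C)[C@@H](C)/C(Cl)=C/C(=O)OC | intermediate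
24 | methyl (2Z,4R,5R,6S,7S,9R,10R)-5,6,7,9-tetrakis(TBS-oxy)-3,10-dichloro-4-methyl-11-oxoundec-2-enoate (C19 aldehyde) | O=C[C@H](Cl)[C@H](O[Si](C)(C)C(C)(C)C)C[C@H](O[Si](C)(C)C(C)(C)C)[C@H](O[Si](C)(C)C(C)(C)C)[C@H](O[Si](C)(C)C(C)(C)C)[C@@H](C)/C(Cl)=C/C(=O)OC | intermediate
25 | but-1-yne | CCC#C | starting material
26 | (E)-but-1-enyl(chloro)zirconocene | CC/C=C/[Zr](Cl)(C1C=CC=C1)C1C=CC=C1 | intermediate (not isolated)
27 | (E)-but-1-enyl(methyl)zinc | CC/C=C/[Zn]C | intermediate (not isolated)
28 | methyl (2Z,4R,5R,6S,7S,9R,10S,11S,12E)-5,6,7,9-tetrakis(TBS-oxy)-3,10-dichloro-11-hydroxy-4-methylpentadeca-2,12-dienoate (C9–C23) | CC/C=C/[C@H](O)[C@H](Cl)[C@H](O[Si](C)(C)C(C)(C)C)C[C@H](O[Si](C)(C)C(C)(C)C)[C@H](O[Si](C)(C)C(C)(C)C)[C@H](O[Si](C)(C)C(C)(C)C)[C@@H](C)/C(Cl)=C/C(=O)OC | intermediate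
29 | methyl (2Z,4R,5R,6S,7S,9R,10R,11S,12E)-5,6,7,9-tetrakis(TBS-oxy)-3,10-dichloro-4-methyl-11-(TES-oxy)pentadeca-2,12-dienoate | CC/C=C/[C@H](O[Si](CC)(CC)CC)[C@H](Cl)[C@H](O[Si](C)(C)C(C)(C)C)C[C@H](O[Si](C)(C)C(C)(C)C)[C@H](O[Si](C)(C)C(C)(C)C)[C@H](O[Si](C)(C)C(C)(C)C)[C@@H](C)/C(Cl)=C/C(=O)OC | intermediate
30 | (2Z,4R,5R,6S,7S,9R,10R,11S,12E)-5,6,7,9-tetrakis(TBS-oxy)-3,10-dichloro-4-methyl-11-(TES-oxy)pentadeca-2,12-dien-1-ol | CC/C=C/[C@H](O[Si](CC)(CC)CC)[C@H](Cl)[C@H](O[Si](C)(C)C(C)(C)C)C[C@H](O[Si](C)(C)C(C)(C)C)[C@H](O[Si](C)(C)C(C)(C)C)[C@H](O[Si](C)(C)C(C)(C)C)[C@@H](C)/C(Cl)=C/CO | intermediate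
31 | (2Z,4R,5R,6S,7S,9R,10R,11S,12E)-5,6,7,9-tetrakis(TBS-oxy)-3,10-dichloro-4-methyl-11-(TES-oxy)pentadeca-2,12-dienal (fragment 1, C9 enal) | CC/C=C/[C@H](O[Si](CC)(CC)CC)[C@H](Cl)[C@H](O[Si](C)(C)C(C)(C)C)C[C@H](O[Si](C)(C)C(C)(C)C)[C@H](O[Si](C)(C)C(C)(C)C)[C@H](O[Si](C)(C)C(C)(C)C)[C@@H](C)/C(Cl)=C/C=O | intermediate
32 | (1S,4S,5S)-4-bromo-6-oxabicyclo[3.2.1]octan-7-one | O=C1O[C@H]2C[C@@H]1CC[C@@H]2Br | starting material
33 | allyl (1S,3S,6R)-7-oxabicyclo[4.1.0]heptane-3-carboxylate | C=CCOC(=O)[C@H]1CC[C@H]2O[C@H]2C1 | intermediate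
34 | allyl (1S,3R,4R)-4-hydroxy-3-(naphthalen-2-ylmethoxy)cyclohexane-1-carboxylate | C=CCOC(=O)[C@H]1CC[C@@H](O)[C@H](OCc2ccc3ccccc3c2)C1 | intermediate
35 | allyl (1S,3R)-3-(naphthalen-2-ylmethoxy)-4-oxocyclohexane-1-carboxylate | C=CCOC(=O)[C@H]1CCC(=O)[C@H](OCc2ccc3ccccc3c2)C1 | intermediate
36 | allyl (1S,3R,4S)-4-hydroxy-3-(naphthalen-2-ylmethoxy)cyclohexane-1-carboxylate | C=CCOC(=O)[C@H]1CC[C@H](O)[C@H](OCc2ccc3ccccc3c2)C1 | intermediate
37 | allyl (1S,3R,4S)-4-(tert-butyldimethylsilyloxy)-3-(naphthalen-2-ylmethoxy)cyclohexane-1-carboxylate | C=CCOC(=O)[C@H]1CC[C@H](O[Si](C)(C)C(C)(C)C)[C@H](OCc2ccc3ccccc3c2)C1 | intermediate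
38 | allyl (1S,3R,4S)-4-(tert-butyldimethylsilyloxy)-3-hydroxycyclohexane-1-carboxylate | C=CCOC(=O)[C@H]1CC[C@H](O[Si](C)(C)C(C)(C)C)[C@H](O)C1 | intermediate
39 | (E)-4-acetoxy-2-methylbut-2-enal | CC(=O)OC/C=C(\C)C=O | starting material
40 | triethyl 4-phosphonocrotonate | CCOC(=O)/C=C/CP(=O)(OCC)OCC | starting material
41 | ethyl (2E,4E,6E)-8-acetoxy-6-methylocta-2,4,6-trienoate | CCOC(=O)/C=C/C=C/C(C)=C/COC(C)=O | intermediate
42 | ethyl (2E,4E,6E)-8-hydroxy-6-methylocta-2,4,6-trienoate | CCOC(=O)/C=C/C=C/C(C)=C/CO | intermediate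
43 | ethyl (2E,4E,6E)-8-bromo-6-methylocta-2,4,6-trienoate | CCOC(=O)/C=C/C=C/C(C)=C/CBr | intermediate
44 | ethyl (2E,4E,6E)-8-(diethoxyphosphoryl)-6-methylocta-2,4,6-trienoate | CCOC(=O)/C=C/C=C/C(C)=C/CP(=O)(OCC)OCC | intermediate
45 | (2E,4E,6E)-8-(diethoxyphosphoryl)-6-methylocta-2,4,6-trienoic acid | OC(=O)/C=C/C=C/C(C)=C/CP(=O)(OCC)OCC | intermediate
46 | allyl (1S,3R,4S)-4-(tert-butyldimethylsilyloxy)-3-{[(2E,4E,6E)-8-(diethoxyphosphoryl)-6-methylocta-2,4,6-trienoyl]oxy}cyclohexane-1-carboxylate (fragment 2) | C=CCOC(=O)[C@H]1CC[C@H](O[Si](C)(C)C(C)(C)C)[C@H](OC(=O)/C=C/C=C/C(C)=C/CP(=O)(OCC)OCC)C1 | intermediate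
47 | allyl ester of the target with TBS ethers at O13, O14, O15, O17 and O4′ and a TES ether at O19 | CC/C=C/[C@H](O[Si](CC)(CC)CC)[C@H](Cl)[C@H](O[Si](C)(C)C(C)(C)C)C[C@H](O[Si](C)(C)C(C)(C)C)[C@H](O[Si](C)(C)C(C)(C)C)[C@H](O[Si](C)(C)C(C)(C)C)[C@@H](C)/C(Cl)=C/C=C/C=C(C)/C=C/C=C/C(=O)O[C@@H]1C[C@@H](C(=O)OCC=C)CC[C@@H]1O[Si](C)(C)C(C)(C)C | intermediate
48 | free acid of the target with TBS ethers at O13, O14, O15, O17 and O4′ and a TES ether at O19 | CC/C=C/[C@H](O[Si](CC)(CC)CC)[C@H](Cl)[C@H](O[Si](C)(C)C(C)(C)C)C[C@H](O[Si](C)(C)C(C)(C)C)[C@H](O[Si](C)(C)C(C)(C)C)[C@H](O[Si](C)(C)C(C)(C)C)[C@@H](C)/C(Cl)=C/C=C/C=C(C)/C=C/C=C/C(=O)O[C@@H]1C[C@@H](C(=O)O)CC[C@@H]1O[Si](C)(C)C(C)(C)C | intermediate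
49 | (1S,3R,4S)-3-{[(2E,4E,6E,8E,10Z,12R,13R,14S,15S,17R,18R,19S,20E)-11,18-dichloro-13,14,15,17,19-pentahydroxy-6,12-dimethyltricosa-2,4,6,8,10,20-hexaenoyl]oxy}-4-hydroxycyclohexane-1-carboxylic acid (CNP0353301.1) | CC/C=C/[C@H](O)[C@H](Cl)[C@H](O)C[C@H](O)[C@H](O)[C@H](O)[C@@H](C)/C(Cl)=C/C=C/C=C(C)/C=C/C=C/C(=O)O[C@@H]1C[C@@H](C(=O)O)CC[C@@H]1O | target

## Step count and risk

Total: 38 steps. Longest linear sequence: 24 steps from L-serine (steps 1–11, 14–23, 36–38).

**Step 7 (key step).** Ring closure of the electron-poor acrylate may stall through chelation of the carbene by the ester carbonyl or divert to oligomers. In the oxidative half, RuO4 may cleave the glycol or oxidise the α-hydroxy lactone further, and it may be less face-selective than osmium. Fallback: from 9, run the metathesis alone with the same catalyst in CH2Cl2 at 40 °C and isolate 10. Then treat 10 with OsO4 (cat.) and N-methylmorpholine N-oxide in acetone/water, the best-documented anti-selective dihydroxylation of 6-substituted dihydropyranones. This returns to the route at 11. The bonds formed and the ring closed are the same.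

**Step 5.** Anti selectivity may erode, because the closed transition state of an uncatalysed allylboration responds less to the α-chlorine than open additions do, and 5 may epimerise during a slow reaction. Fallback: from 5, use reagent control with the B-allyldiisopinocampheylborane enantiomer that adds to the Re face of 5, (+)-Ipc2B(allyl) from (−)-α-pinene, in Et2O at −78 °C with NaBO3·4H2O work-up. Reagent and Cornforth preference then reinforce each other, and the route is rejoined at 7.

**Step 17.** Chloride addition to the hindered ynoate may be slow, and silyl ethers may be lost by acetolysis at 80 °C.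

**Step 20.** Facial selectivity may erode if the Lewis-acidic zinc or zirconium species coordinates the chlorine or the C17 silyloxy group. Enolisation and β-elimination of 24 may compete if addition is slow. Fallback: from 26, iodinolysis (I2, CH2Cl2, 0 °C) gives (E)-1-iodobut-1-ene F1. Nozaki–Hiyama–Kishi coupling of F1 with 24 (CrCl2, NiCl2 cat., DMSO/THF, rt), a non-basic alkenylchromium addition that tolerates esters, returns to 28.

**Step 36.** The delocalised phosphonate anion may scramble the C6=C7 geometry, the new C8=C9 bond may form as an E/Z mixture, and deprotonation at C12 of 31 may compete. Fallback: two shorter olefinations, setting out from 31 and 38. Enal 31 and ethyl (E)-4-(diethoxyphosphoryl)-2-methylbut-2-enoate (LiN(SiMe3)2, THF, −78 °C) give the ethyl C5–C23 trienoate F2. Reduction with i-Bu2AlH gives the C5 alcohol F3, and Dess–Martin oxidation gives the C5 trienal F4. Alcohol 38 and (E)-4-(diethoxyphosphoryl)but-2-enoic acid (EDC·HCl, DMAP) give allyl (1S,3R,4S)-4-(tert-butyldimethylsilyloxy)-3-{[(E)-4-(diethoxyphosphoryl)but-2-enoyl]oxy}cyclohexane-1-carboxylate F5. Horner–Wadsworth–Emmons reaction of F4 with F5 forms C4=C5 and returns to 47.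

**Step 38.** Cleavage of the three contiguous silyl ethers at C13–C15 may be slow, and long exposure of the free acid to acidic fluoride may cause acyl migration or loss of material on isolation. Fallback: reverse the last two operations. From 47, desilylate the neutral ester with 48 % aq. HF in MeCN at 0 °C → rt to give the allyl ester of the target F6, which can be purified on silica. Deallylation with Pd(PPh3)4 and N-methylaniline in THF then returns to 49.

## Further compounds

F0 | step 7 | none | none
F0 | step 5 | none | none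
F1 | step 20 | (E)-1-iodobut-1-ene | CC/C=C/I
F2 | step 36 | ethyl ester of the C5–C23 acid: (2E,4E,6Z,8R,9R,10S,11S,13R,14R,15S,16E)-9,10,11,13-tetrakis(TBS-oxy)-7,14-dichloro-2,8-dimethyl-15-(TES-oxy)nonadeca-2,4,6,16-tetraenoate | CC/C=C/[C@H](O[Si](CC)(CC)CC)[C@H](Cl)[C@H](O[Si](C)(C)C(C)(C)C)C[C@H](O[Si](C)(C)C(C)(C)C)[C@H](O[Si](C)(C)C(C)(C)C)[C@H](O[Si](C)(C)C(C)(C)C)[C@@H](C)/C(Cl)=C/C=C/C=C(C)/C(=O)OCC
F3 | step 36 | C5 alcohol: (2E,4E,6Z,8R,9R,10S,11S,13R,14R,15S,16E)-9,10,11,13-tetrakis(TBS-oxy)-7,14-dichloro-2,8-dimethyl-15-(TES-oxy)nonadeca-2,4,6,16-tetraen-1-ol | CC/C=C/[C@H](O[Si](CC)(CC)CC)[C@H](Cl)[C@H](O[Si](C)(C)C(C)(C)C)C[C@H](O[Si](C)(C)C(C)(C)C)[C@H](O[Si](C)(C)C(C)(C)C)[C@H](O[Si](C)(C)C(C)(C)C)[C@@H](C)/C(Cl)=C/C=C/C=C(C)/CO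
F4 | step 36 | C5 trienal: (2E,4E,6Z,8R,9R,10S,11S,13R,14R,15S,16E)-9,10,11,13-tetrakis(TBS-oxy)-7,14-dichloro-2,8-dimethyl-15-(TES-oxy)nonadeca-2,4,6,16-tetraenal | CC/C=C/[C@H](O[Si](CC)(CC)CC)[C@H](Cl)[C@H](O[Si](C)(C)C(C)(C)C)C[C@H](O[Si](C)(C)C(C)(C)C)[C@H](O[Si](C)(C)C(C)(C)C)[C@H](O[Si](C)(C)C(C)(C)C)[C@@H](C)/C(Cl)=C/C=C/C=C(C)/C=O
F5 | step 36 | allyl (1S,3R,4S)-4-(tert-butyldimethylsilyloxy)-3-{[(E)-4-(diethoxyphosphoryl)but-2-enoyl]oxy}cyclohexane-1-carboxylate | C=CCOC(=O)[C@H]1CC[C@H](O[Si](C)(C)C(C)(C)C)[C@H](OC(=O)/C=C/CP(=O)(OCC)OCC)C1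
F6 | step 38 | allyl ester of the target (all hydroxyls free) | CC/C=C/[C@H](O)[C@H](Cl)[C@H](O)C[C@H](O)[C@H](O)[C@H](O)[C@@H](C)/C(Cl)=C/C=C/C=C(C)/C=C/C=C/C(=O)O[C@@H]1C[C@@H](C(=O)OCC=C)CC[C@@H]1O
A1 | alternative 1 | (4S,5S)-4,5-dicyclohexyl-2-methyl-1,3,2-dioxaborolane | CB1O[C@@H](C2CCCCC2)[C@H](C2CCCCC2)O1
A2 | alternative 1 | C10–C15 boronic ester with C12 methyl and vinyl, three 4-methoxybenzyl ethers at O13–O15 and boron on C15 | C[C@@H](C=C)[C@@H](OCc1ccc(OC)cc1)[C@@H](OCc1ccc(OC)cc1)[C@@H](OCc1ccc(OC)cc1)B1O[C@@H](C2CCCCC2)[C@H](C2CCCCC2)O1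
A3 | alternative 2 | (S)-3-(tert-butyldiphenylsilyloxy)-2-methylpropanal (C11–C13) | O=C[C@@H](C)CO[Si](c1ccccc1)(c1ccccc1)C(C)(C)C
A4 | alternative 2 | (1E)-4-(benzoyloxy)-1-methoxy-3-(trimethylsilyloxy)buta-1,3-diene | CO/C=C/C(O[Si](C)(C)C)=COC(=O)c1ccccc1
A5 | alternative 2 | trans-2,3-disubstituted 2,3-dihydro-4H-pyran-4-one holding C11–C17 (C14 benzoate, C15 ketone) | O=C1C=CO[C@H]([C@@H](C)CO[Si](c2ccccc2)(c2ccccc2)C(C)(C)C)[C@H]1OC(=O)c1ccccc1
A6 | alternative 3 | tert-butyl carbonate on O15 of the (E)-C17=C18 homoallylic alcohol (C11–C19, C13/C14 acetonide) | CC(C)(C)OC(=O)O[C@H]([C@@H]1OC(C)(C)O[C@@H]1[C@@H](C)CO[Si](c1ccccc1)(c1ccccc1)C(C)(C)C)C/C=C/CO[Si](C)(C)C(C)(C)C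
A7 | alternative 3 | cis-4,6-disubstituted 1,3-dioxan-2-one spanning O15 and O17 with the C18 chloride in the side chain | O=C1O[C@H]([C@@H]2OC(C)(C)O[C@@H]2[C@@H](C)CO[Si](c2ccccc2)(c2ccccc2)C(C)(C)C)C[C@@H](O1)[C@@H](Cl)CO[Si](C)(C)C(C)(C)C
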